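(The runs were computed for an exercise; the scatter is artificial.)

The north-east flask still holds 22.0% of its substrate at 4.00 h, and the flask asked about is that same flask, to be judged at 5.0 h.

common to all: substrate 0.65 M
- north-east: reagent 0.78 M; free catalyst 32 mM; the very flask that is asked about, followed so far
- west: reagent 0.78 M; free catalyst 64 mM; run made earlier
- flask: reagent 0.780 M; free catalyst 32 mM; time 5.0 h

- north-east (time / h: target / %, substrate / %): 0.333: 35.7, 67.6; 0.667: 48.4, 49.2; 1.00: 56.3, 40.6; 2.00: 68.7, 28.4; 4.00: 73.8, 22.0
- west (time / min: target / %, substrate / %): 2.00: 5.9, 97.1; 4.00: 9.1, 91.0; 6.00: 11.7, 86.2; 12.0: 23.6, 76.8; 25.0: 37.4, 60.7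

(each reading ± 1 percentage point)

- what is taken out of target is counted as made
- additions bring no volume worth counting

- theta: at 5.0 h take out 90% of the target then present, then wait 10 h
- zeta: at 5.0 h add free catalyst, 100% of the amount charged, then wait 10 h
- delta: change nothing and wait 10 h more
- beta: at 5.0 h add reagent, 50.0% of the amount charged, then wait 10 h

- target, in percent of the substrate first charged, at 5.0 h
- the option that brings most further target ("none" if no option brings more than 2 percentage points) (theta / zeta / delta / beta / none)
- target present, with what was taken out counted in, in percent of the substrate first charged, after zeta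
- target present, with what was taken out counted in, in percent of the substrate first charged, after delta

1. Reagent is not read. Counting one reagent per target formed puts the reagent left in the north-east flask at 38.5% of its charge at 4.00 h, as an estimate.

2. Two numbers seem at odds: both partners remain, yet target rises by 5.1 percentage points from 2.00 h to 4.00 h, after 35.7% in the first 0.333 h.

3. A reversible step clears this. The reaction quotient in fractions of the charge, target over substrate times reagent, reads 8.71 at 4.00 h. Its common logarithm, 0.940, is the quotient exponent. At 2.00 h the exponent read 0.753, so in the north-east flask it is still rising while target slows.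

4. Taking 0.940 as a working ceiling, with the closed balance, this text's own reckoning puts target at 76.1% at 5.0 h, with reagent at 36.6%.

5. In powers of ten, theta takes 1.00 off the exponent at the moment of action, more than the 0.374 that beta takes off; at that moment delta and zeta shift none of the three fractions. Theta is the reckoned choice.

6. The forecast gives 75%, theta, 75.9% after zeta and 75.8% after delta, holding that “Waiting or adding catalyst gains under 1 point”.

The flask gives 74.8% and theta, which brings 11 points against 6.5 points for beta. After delta it holds 72.2%; after zeta, 68.7%, below the forecast. At 5.00 h the flask also holds 4.58% of isomer of the product, which the quotient does not count.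

    substrate + reagent ⇌ target (K = 19.0 M⁻¹, k = 5.30 × 10⁻⁴ M⁻¹ s⁻¹)
    substrate + reagent ⇌ isomer of the product (K = 98.0 M⁻¹, k = 7.80 × 10⁻⁶ M⁻¹ s⁻¹)
    target + free catalyst ⇌ isomer of the product + free catalyst, rate k3*[free catalyst]*[target] forward; the back reaction follows from the equilibrium constant (k = 3.60 × 10⁻⁴ M⁻¹ s⁻¹)
    2 reagent → self-condensation product (k = 1.80 × 10⁻⁵ M⁻¹ s⁻¹)
    free catalyst → spent catalyst (k = 1.90 × 10⁻⁴ s⁻¹)

The flask's state at 5.00 h has exponent 1.16, higher than the 0.940 reckoned from the readings at 4.00 h, and the backward rate of the step to target stands at 96.6% of its forward rate. Part of the ceiling is the return of target, acting together with reagent running short at 25.4%: the run without that return reaches 87.1%. In the neighbour flask with 1.6 M of substrate, reagent is the limiting reagent at 0.487 equiv, and exponent 0.940 gives target 44.3%. Computed, that flask holds 42.3% of target at 5.00 h.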